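**Assumption:** genipin, the commercial iridoid aglycone (1R,4aS,7aS), is taken as an acceptable commercially available starting material. Iridoid numbering is used throughout: C1 acetal, O2, C3=C4 enol ether, C5/C9 ring fusion, C6–C8 cyclopentane, C10 on C8, C11 on C4. β means the face of H-9. The target is 1β-O-isovaleryl, 7β-OH, 8α-OH, 8β-CH2O-isovaleryl, 9β-H, i.e. (1S,7S,8R,9S) in iridoid numbering.

## Retrosynthetic overview

1. Target ⇐ triol 11 by primary-selective acetylation of 11-OH ⇐ dienone-enal 10 by Luche reduction (resets C7, unmasks C11).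
2. 10 ⇐ trans-diol 9 by one-pot IBX oxidation/dehydrogenation (introduces Δ5,6).
3. 9 ⇐ 7β,8β-epoxide 8 by opening assisted by the C10 isovalerate, with inversion at C8 ⇐ alkene 7.
4. 7 ⇐ genipin 1 by an ester→aldehyde swap (TBS, DIBAL, MnO2) followed by double isovalerylation (fixes 1β-O-acyl).
5. Rings: none are constructed. The cis-fused cyclopenta[c]pyran (C1, C9) comes intact from genipin; the only ring made is a transient oxirane (step 6), opened in step 7.

## Route

**Step 1**
Reactants: 1 genipin
Product: 2, 1β,10-bis-O-TBS-genipin (methyl ester retained, 5β-H, 9β-H)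
Conditions: TBSCl (2.5 eq), imidazole, DMAP (cat.), DMF, 0 °C → rt
Reagents that add atoms: TBSCl, CC(C)(C)[Si](C)(C)Cl
Why: Silylation of the primary allylic OH and the lactol OH protects both before hydride reduction; the anomeric ratio at C1 is irrelevant because C1 is reset in step 5.

**Step 2**
Reactants: 2
Product: 3, 1β,10-bis-O-TBS-11-alcohol (C4–CH2OH)
Conditions: DIBAL-H (3 eq), CH2Cl2, −78 °C; Rochelle salt work-up
Reagents that add atoms: none
Why: DIBAL 1,2-reduction of the vinylogous carbonate ester to the allylic alcohol; silyl ether and silyl acetal are inert.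

**Step 3**
Reactants: 3
Product: 4, 1β,10-bis-O-TBS-11-aldehyde (4-formyl enol ether)
Conditions: activated MnO2, CH2Cl2, rt
Reagents that add atoms: none
Why: Allylic oxidation gives a β-alkoxy-enal, which keeps the enol ether electron-poor for steps 6–8 and lets C11 be reduced at the end without touching esters.

**Step 4**
Reactants: 4
Product: 5, (1R,4aS,7aS)-1-hydroxy-7-(hydroxymethyl)-1,4a,5,7a-tetrahydrocyclopenta[c]pyran-4-carbaldehyde (lactol, mainly 1β-OH)
Conditions: HF·pyridine, pyridine/THF, 0 °C → rt
Reagents that add atoms: none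
Why: Buffered fluoride desilylation frees exactly the two hydroxyls (O1, O10) that carry isovalerate in the target.

**Step 5**
Reactants: 5; 6 isovaleric anhydride
Product: 7, (1S,4aS,7aS)-4-formyl-1-(3-methylbutanoyloxy)-7-[(3-methylbutanoyloxy)methyl]-1,4a,5,7a-tetrahydrocyclopenta[c]pyran
Conditions: (iBuCO)2O (2.5 eq), pyridine, DMAP (cat.), CH2Cl2, 0 °C
Reagents that add atoms: isovaleric anhydride, CC(C)CC(=O)OC(=O)CC(C)C
Why: DMAP-catalysed acylation of the primary alcohol and the lactol; the lactol reacts through its predominant equatorial 1β-OH (H-1 trans to H-9, as in genipin), setting the 1β-acyloxy acetal, with any 1α anomer removed by chromatography.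

**Step 6**
Reactants: 7
Product: 8, 7β,8β-epoxide of 7 (oxirane O on the H-5/H-9 face, C10 now α)
Conditions: mCPBA (1.2 eq), NaHCO3, CH2Cl2, 0 °C
Reagents that add atoms: mCPBA, OOC(=O)c1cccc(Cl)c1
Why: Prilezhaev epoxidation of the only nucleophilic alkene (the enol ether is deactivated as a vinylogous formate), from the convex β-face of the cis-fused bicycle; this fixes the 7β C–O bond and sets up C8 for inversion.

**Step 7**
Reactants: 8
Product: 9, (1S,4aS,6S,7R,7aS)-4-formyl-6,7-dihydroxy-1-(3-methylbutanoyloxy)-7-[(3-methylbutanoyloxy)methyl]-1,4a,5,6,7,7a-hexahydrocyclopenta[c]pyran (7β-OH, 8α-OH, 8β-CH2O-isovaleryl)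
Conditions: BF3·OEt2 (0.3 eq), CH2Cl2, −40 → 0 °C; then THF/H2O, rt
Reagents that add atoms: water, O
Why: Lewis-acid epoxide opening with neighbouring-group participation: the C10 ester carbonyl attacks tertiary C8 5-exo from the α-face (Winstein-type dioxolanylium ion, inversion at C8). Hydrolysis returns the acyl group to the primary O-10, leaving 8α-OH and the untouched 7β-OH; direct water attack at C8 would give the same product.

**Step 8**
Reactants: 9
Product: 10, (1S,7R,7aS)-4-formyl-7-hydroxy-1-(3-methylbutanoyloxy)-7-[(3-methylbutanoyloxy)methyl]-6-oxo-1,6,7,7a-tetrahydrocyclopenta[c]pyran (Δ5,6-7-one)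
Conditions: IBX (3.5 eq), 4-methoxypyridine N-oxide, DMSO, 25 → 45 °C
Reagents that add atoms: none
Why: IBX oxidises the secondary alcohol and then dehydrogenates the ketone (Nicolaou IBX dehydrogenation) on its only enolisable side (C6/C5), giving the push–pull dienone under base-free conditions; C5 and C7 are deliberately erased while the quaternary C8 and C9 are untouched.

**Step 9**
Reactants: 10
Product: 11, (1S,6S,7R,7aS)-6,7-dihydroxy-4-(hydroxymethyl)-1-(3-methylbutanoyloxy)-7-[(3-methylbutanoyloxy)methyl]-1,6,7,7a-tetrahydrocyclopenta[c]pyran (11-deacetyl target)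
Conditions: NaBH4, CeCl3·7H2O, MeOH/THF, −78 → −40 °C; NaHCO3 quench
Reagents that add atoms: none
Why: Luche 1,2-reduction of both the enal and the dienone without touching the esters; hydride attacks C7 from the α-face, anti to the bulky 8β-CH2O-acyl group and syn to the small 8α-OH, giving the 7β-alcohol trans to 8-OH.

**Step 10**
Reactants: 11; 12 acetic anhydride
Product: 13, target
Conditions: Ac2O (1.1 eq), 2,4,6-collidine, CH2Cl2, −20 °C; neutral work-up
Reagents that add atoms: acetic anhydride, CC(=O)OC(C)=O
Why: Kinetically selective acetylation of the unhindered primary allylic 11-OH over the secondary 7-OH (flanked by quaternary C8) and the tertiary 8-OH.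

## Compound list

1 | Genipin, methyl (1R,4aS,7aS)-1-hydroxy-7-(hydroxymethyl)-1,4a,5,7a-tetrahydrocyclopenta[c]pyran-4-carboxylate | COC(=O)C1=CO[C@@H](O)[C@H]2[C@@H]1CC=C2CO | starting material
2 | 1β,10-Bis-O-TBS-genipin | COC(=O)C1=CO[C@@H](O[Si](C)(C)C(C)(C)C)[C@H]2[C@@H]1CC=C2CO[Si](C)(C)C(C)(C)C | intermediate
3 | 1β,10-Bis-O-TBS-11-alcohol | OCC1=CO[C@@H](O[Si](C)(C)C(C)(C)C)[C@H]2[C@@H]1CC=C2CO[Si](C)(C)C(C)(C)C | intermediate
4 | 1β,10-Bis-O-TBS-11-aldehyde | O=CC1=CO[C@@H](O[Si](C)(C)C(C)(C)C)[C@H]2[C@@H]1CC=C2CO[Si](C)(C)C(C)(C)C | intermediate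
5 | 4-Formyl lactol diol (genipin with CHO in place of CO2Me) | O=CC1=CO[C@@H](O)[C@H]2[C@@H]1CC=C2CO | intermediate
6 | Isovaleric (3-methylbutanoic) anhydride | CC(C)CC(=O)OC(=O)CC(C)C | starting material
7 | 1β,10-Di-O-isovaleryl-11-aldehyde, Δ7,8 | O=CC1=CO[C@@H](OC(=O)CC(C)C)[C@H]2[C@@H]1CC=C2COC(=O)CC(C)C | intermediate
8 | 7β,8β-Epoxide of 7 | O=CC1=CO[C@@H](OC(=O)CC(C)C)[C@H]2[C@@H]1C[C@@H]3O[C@]23COC(=O)CC(C)C | intermediate
9 | 7β,8α-Diol, 1,10-diisovalerate, 11-aldehyde (5β-H) | O=CC1=CO[C@@H](OC(=O)CC(C)C)[C@H]2[C@@H]1C[C@H](O)[C@]2(O)COC(=O)CC(C)C | intermediate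
10 | Δ5,6-7-Oxo-8α-hydroxy dienone-enal | O=CC1=CO[C@@H](OC(=O)CC(C)C)[C@H]2C1=CC(=O)[C@]2(O)COC(=O)CC(C)C | intermediate
11 | 11-Deacetyl derivative of the target (7β,8α,11-triol) | OCC1=CO[C@@H](OC(=O)CC(C)C)[C@H]2C1=C[C@H](O)[C@]2(O)COC(=O)CC(C)C | intermediate
12 | Acetic anhydride | CC(=O)OC(C)=O | starting material
13 | Target | CC(=O)OCC1=CO[C@@H](OC(=O)CC(C)C)[C@H]2C1=C[C@H](O)[C@]2(O)COC(=O)CC(C)C | target

## Summary

Total steps: 10. Longest linear sequence: 10 (fully linear from genipin).

Three steps most likely to fail, each with a fallback: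

1. **Steps 6–7 (C8 configuration).** Epoxidation on the wrong face, opening at C7, or acyl scrambling through an ortho ester would give the wrong C8 epimer or ester position. Fallback: switch to reagent control. Run a Sharpless asymmetric epoxidation on the free C10 allylic alcohol (before acylation), then a Payne rearrangement (inversion at C8) to the valtrate-type 7β-hydroxy-8α,10-spiro-epoxide, and open it at C10 with caesium isovalerate.

2. **Step 8 (one-pot IBX oxidation/dehydrogenation).** It may stall at the ketone, or trigger γ-enolisation at C9 and loss of the C1 acyloxy group. Fallback: oxidise with Dess–Martin periodinane to the 7-ketone, then introduce the alkene by α-selenenylation and selenoxide syn-elimination (PhSeCl gives 6β-SePh from the convex face; H2O2 eliminates toward H-5β).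

3. **Step 9 (C7 facial selectivity and lability of the dienyl diol).** Fallback: split the reduction. Reduce only the aldehyde (NaBH4, −78 °C), acetylate the single primary OH, then reduce the ketone last under reagent control (CBS/catecholborane or a ketoreductase). This also removes the need for the selective acetylation in step 10.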